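**Retrosynthetic overview** (carotenoid numbering: unprimed locants for the keto half with ring A, primed locants for the acetylenic half with ring B)

1. The C40 target is opened last at the C8'–C9' bond: the terminal C–H of a C11 ring B alkyne is added across the C9'≡C10' triple bond of a 9',10'-didehydro C29 polyenynone. One operation should give the fragment bond and the (9'E) trisubstituted olefin, with no protecting group and no by-product.
2. Enabling feature: the C7'≡C8' alkyne on ring B sits directly on C9' of the C9'=C10' olefin, and this olefin is conjugated through six further C=C bonds with the C8 ketone. In the precursor the C9'≡C10' alkyne is therefore a vinylogous ynone whose methyl-bearing end (C9') should accept the alkynyl group.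
3. The C29 polyenynone is opened at C9=C10 (Horner–Wadsworth–Emmons) into a ring A β-ketophosphonate and a C16 polyenynal; the latter comes from the C10 dialdehyde by a propargyl-phosphonate olefination and a two-carbon Wittig homologation.
4. No ring is constructed. Rings A and B both come from ketoisophorone through one asymmetric transfer hydrogenation: ring B by conjugate reduction/enol triflation and Sonogashira coupling (the carbinol becomes C3'), ring A by a face-selective 1,2-addition that sets C6, after which the controlling carbinol is oxidised to the C3 ketone.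
5. Order: ring B alkyne and ring A ketophosphonate in parallel from a common silyl ether, then the chain, the C9=C10 union, and finally the alkyne–alkyne addition.

Key step: step 13

Remark (assumption): ketoisophorone, (2E,4E,6E)-2,7-dimethylocta-2,4,6-trienedial, diethyl (3-oxobutan-2-yl)phosphonate, 1-bromobut-2-yne, ethynyltrimethylsilane and (triphenylphosphoranylidene)acetaldehyde are taken as purchased; all polyenes are handled under argon in dim light.

**Route**

Step 1
Reactants: 1 2,6,6-trimethylcyclohex-2-ene-1,4-dione (ketoisophorone)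
Product: 2 (4S)-4-hydroxy-2,6,6-trimethylcyclohex-2-en-1-one
Conditions: RuCl(p-cymene)[(S,S)-TsDPEN] (1 mol %), KOH (2.5 mol %), i-PrOH, rt
Reagents that add atoms: none
Why: Noyori asymmetric transfer hydrogenation: the ruthenium hydride should reduce only the unhindered C4 carbonyl (C1 is screened by the gem-dimethyl carbon and the methyl-bearing olefin carbon), and with the (S,S)-ligand hydride is expected on the face that gives the (S)-carbinol, the C2=C3 bond taking the place of the aryl group of an aryl ketone.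

Step 2
Reactants: 2 (4S)-4-hydroxy-2,6,6-trimethylcyclohex-2-en-1-one
Product: 3 (4S)-4-[(tert-butyldimethylsilyl)oxy]-2,6,6-trimethylcyclohex-2-en-1-one
Conditions: TBSCl, imidazole, DMF, rt
Reagents that add atoms: tert-butyldimethylsilyl chloride (TBSCl), CC(C)(C)[Si](C)(C)Cl
Why: Imidazole-promoted silylation of the secondary allylic alcohol, which does not touch the stereocenter.

Step 3
Reactants: 3 (4S)-4-[(tert-butyldimethylsilyl)oxy]-2,6,6-trimethylcyclohex-2-en-1-one
Product: 5 (4R)-4-[(tert-butyldimethylsilyl)oxy]-2,6,6-trimethylcyclohex-1-en-1-yl trifluoromethanesulfonate, via lithium enolate 4 (not isolated)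
Conditions: LiBH(s-Bu)3 (L-Selectride, 1.1 equiv), THF, −78 °C; then PhNTf2 (1.2 equiv), −78 °C to rt
Reagents that add atoms: N-phenylbis(trifluoromethanesulfonimide) (PhNTf2), O=S(=O)(N(c1ccccc1)S(=O)(=O)C(F)(F)F)C(F)(F)F
Why: Conjugate reduction–enolate trapping: the bulky borohydride cannot reach the C1 carbonyl between two fully substituted carbons and should deliver hydride to C3, so the enolate forms regiospecifically between C1 and C2 and is O-sulfonylated to the enol triflate, the silyloxy stereocenter being untouched (its descriptor changes to R only through the priorities).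

Step 4
Reactants: 5 (4R)-4-[(tert-butyldimethylsilyl)oxy]-2,6,6-trimethylcyclohex-1-en-1-yl trifluoromethanesulfonate, 6 ethynyltrimethylsilane
Product: 7 tert-butyldimethyl({(1R)-3,5,5-trimethyl-4-[(trimethylsilyl)ethynyl]cyclohex-3-en-1-yl}oxy)silane
Conditions: Pd(PPh3)4 (5 mol %), CuI (10 mol %), Et3N, DMF, 50 °C, sealed tube
Reagents that add atoms: none
Why: Sonogashira coupling (zerovalent palladium with CuI) of an enol triflate with a terminal alkyne; 2,6,6-trisubstituted cyclohexenyl triflates are established partners in this coupling.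

Step 5
Reactants: 7 tert-butyldimethyl({(1R)-3,5,5-trimethyl-4-[(trimethylsilyl)ethynyl]cyclohex-3-en-1-yl}oxy)silane
Product: 8 (1R)-4-ethynyl-3,5,5-trimethylcyclohex-3-en-1-ol
Conditions: Bu4NF (3 equiv), THF, 0 °C to rt
Reagents that add atoms: none
Why: Fluoride-induced desilylation should cleave the C(sp)–Si and the O–Si bond in one operation and leave the enyne and the carbinol stereocenter (3'R of the target) intact.

Step 6
Reactants: 3 (4S)-4-[(tert-butyldimethylsilyl)oxy]-2,6,6-trimethylcyclohex-2-en-1-one, 9 diethyl (3-oxobutan-2-yl)phosphonate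
Product: 11 diethyl {4-[(1S,4S)-4-[(tert-butyldimethylsilyl)oxy]-1-hydroxy-2,6,6-trimethylcyclohex-2-en-1-yl]-3-oxobutan-2-yl}phosphonate, via phosphonate dianion 10 (not isolated)
Conditions: 9 (1.5 equiv), NaH, THF, 0 °C; n-BuLi, 0 °C; then 3, −78 to −40 °C; AcOH quench at −78 °C
Reagents that add atoms: none
Why: Aldol-type 1,2-addition of a β-ketophosphonate dianion through its terminal carbanion to a ketone that cannot be enolised at either α-carbon; the new tertiary carbinol (C6 of the target) is set by substrate control, since in the half-chair with the silyloxy group pseudo-equatorial one methyl of the gem-dimethyl carbon is axial and blocks its face, so the nucleophile should enter from the opposite face (syn to the silyloxy group) and leave the hydroxyl trans to it, (1S,4S); the phosphorus-bearing carbon forms as an inconsequential epimer mixture.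

Step 7
Reactants: 11 diethyl {4-[(1S,4S)-4-[(tert-butyldimethylsilyl)oxy]-1-hydroxy-2,6,6-trimethylcyclohex-2-en-1-yl]-3-oxobutan-2-yl}phosphonate
Product: 12 diethyl {4-[(1S,4S)-1,4-dihydroxy-2,6,6-trimethylcyclohex-2-en-1-yl]-3-oxobutan-2-yl}phosphonate
Conditions: HF·pyridine, pyridine, THF, 0 °C to rt
Reagents that add atoms: none
Why: Desilylation with buffered HF·pyridine removes the allylic silyl ether without base, so the tertiary β-hydroxy ketone is not exposed to retro-aldol conditions.

Step 8
Reactants: 12 diethyl {4-[(1S,4S)-1,4-dihydroxy-2,6,6-trimethylcyclohex-2-en-1-yl]-3-oxobutan-2-yl}phosphonate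
Product: 13 diethyl {4-[(1S)-1-hydroxy-2,6,6-trimethyl-4-oxocyclohex-2-en-1-yl]-3-oxobutan-2-yl}phosphonate
Conditions: MnO2 (activated, 15 equiv), CH2Cl2, rt
Reagents that add atoms: none
Why: Allylic oxidation with activated MnO2 should convert only the secondary allylic alcohol (the tertiary alcohol cannot be oxidised), which reveals the ring enone of the target and removes the carbinol that controlled step 6.

Step 9
Reactants: 14 1-bromobut-2-yne
Product: 15 diethyl but-2-yn-1-ylphosphonate
Conditions: P(OEt)3 (1.2 equiv), neat, 120 °C, EtBr distilled off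
Reagents that add atoms: triethyl phosphite, CCOP(OCC)OCC
Why: Michaelis–Arbuzov reaction of a primary propargylic bromide, in which the internal alkyne disfavours the allenic substitution product.

Step 10
Reactants: 15 diethyl but-2-yn-1-ylphosphonate, 16 (2E,4E,6E)-2,7-dimethylocta-2,4,6-trienedial
Product: 18 (2E,4E,6E,8E)-2,7-dimethyldodeca-2,4,6,8-tetraen-10-ynal, via sodium phosphonate carbanion 17 (not isolated)
Conditions: 15, NaN(SiMe3)2 (1.0 equiv), THF, −78 °C; cannulated into 16 (3 equiv), THF, −78 to 0 °C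
Reagents that add atoms: none
Why: Horner–Wadsworth–Emmons olefination with a propargylic phosphonate carbanion should give the (E)-enyne (the C11'=C12' bond), and inverse addition to an excess of the symmetric dialdehyde keeps the reaction at mono-olefination.

Step 11
Reactants: 18 (2E,4E,6E,8E)-2,7-dimethyldodeca-2,4,6,8-tetraen-10-ynal, 19 (triphenylphosphoranylidene)acetaldehyde
Product: 20 (2E,4E,6E,8E,10E)-4,9-dimethyltetradeca-2,4,6,8,10-pentaen-12-ynal
Conditions: 19 (1.05 equiv), toluene, 80 °C, dark
Reagents that add atoms: none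
Why: Wittig reaction with the stabilised formylmethylene ylide homologates the α-methyl enal by two carbons to the (E)-enal (the C11=C12 bond); one equivalent of ylide limits a second homologation.

Step 12
Reactants: 13 diethyl {4-[(1S)-1-hydroxy-2,6,6-trimethyl-4-oxocyclohex-2-en-1-yl]-3-oxobutan-2-yl}phosphonate, 20 (2E,4E,6E,8E,10E)-4,9-dimethyltetradeca-2,4,6,8,10-pentaen-12-ynal
Product: 21 (4S)-4-hydroxy-3,5,5-trimethyl-4-[(3E,5E,7E,9E,11E,13E)-3,7,12-trimethyl-2-oxoheptadeca-3,5,7,9,11,13-hexaen-15-yn-1-yl]cyclohex-2-en-1-one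
Conditions: Ba(OH)2·8H2O (activated, 0.8 equiv), THF/H2O (40:1), rt, dark
Reagents that add atoms: none
Why: Horner–Wadsworth–Emmons olefination of an α-methyl β-ketophosphonate under mild Ba(OH)2 activation should give the (E)-trisubstituted enone (C9=C10); the phosphonate is by far the most acidic site, so the tertiary aldol and the γ-hydroxy enone should not be deprotonated.

Step 13
Reactants: 8 (1R)-4-ethynyl-3,5,5-trimethylcyclohex-3-en-1-ol, 21 (4S)-4-hydroxy-3,5,5-trimethyl-4-[(3E,5E,7E,9E,11E,13E)-3,7,12-trimethyl-2-oxoheptadeca-3,5,7,9,11,13-hexaen-15-yn-1-yl]cyclohex-2-en-1-one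
Product: 22 (4S)-4-hydroxy-4-[(3E,5E,7E,9E,11E,13E,15E)-18-[(4R)-4-hydroxy-2,6,6-trimethylcyclohex-1-en-1-yl]-3,7,12,16-tetramethyl-2-oxooctadeca-3,5,7,9,11,13,15-heptaen-17-yn-1-yl]-3,5,5-trimethylcyclohex-2-en-1-one (the target)
Conditions: Pd(OAc)2 (5 mol %), tris(2,6-dimethoxyphenyl)phosphine (5 mol %), 8 (1.5 equiv), benzene, rt, dark, argon
Reagents that add atoms: none
Why: Proposed new method: divalent palladium acetate carrying the bulky electron-rich phosphine should deprotonate the terminal alkyne of 8 with help of acetate to an alkynylpalladium species, which adds syn across the C9'≡C10' triple bond of 21 with the alkynyl group going to C9' (the methyl-bearing end remote from the carbonyl) and palladium to C10', where the charge is delocalised along the polyene into the C8 ketone as a vinylogous palladium enolate; protonolysis of the C10'–Pd bond by acetic acid with retention then releases 22 and returns the catalyst. The closest known reaction type is the Pd(OAc)2/tris(2,6-dimethoxyphenyl)phosphine-catalysed cross-addition of terminal donor alkynes to acceptor alkynes such as ynoates and ynones, which gives (E)-enynes by the same syn addition; what is new is that the acceptor is activated only vinylogously, through six C=C bonds. No ring is closed and no stereocenter is formed; the one new stereo-element, the (9'E) geometry of the trisubstituted C9'=C10' bond, is fixed by the syn carbopalladation and the stereoretentive protonolysis (alkynyl group and H cis, methyl group and C11' cis). The step needs regioselectivity for C9' over C10', which the polarisation of the polyenynone and the smaller methyl terminus both favour, and cross-addition over self-addition of 8, which is secured because the triple bond of 8 is flanked by a fully substituted ring carbon and is a poor acceptor. Both free hydroxyl groups, both enones and the polyene should be inert to these near-neutral conditions, so no protecting group is needed and the addition can be the last step.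

**Compound list**

1 | 2,6,6-trimethylcyclohex-2-ene-1,4-dione (ketoisophorone) | CC1=CC(=O)CC(C)(C)C1=O | starting material
2 | (4S)-4-hydroxy-2,6,6-trimethylcyclohex-2-en-1-one | CC1=C[C@@H](O)CC(C)(C)C1=O | intermediate
3 | (4S)-4-[(tert-butyldimethylsilyl)oxy]-2,6,6-trimethylcyclohex-2-en-1-one | CC1=C[C@@H](O[Si](C)(C)C(C)(C)C)CC(C)(C)C1=O | intermediate
4 | lithium (4R)-4-[(tert-butyldimethylsilyl)oxy]-2,6,6-trimethylcyclohex-1-en-1-olate | [Li+].CC1=C([O-])C(C)(C)C[C@H](O[Si](C)(C)C(C)(C)C)C1 | intermediate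
5 | (4R)-4-[(tert-butyldimethylsilyl)oxy]-2,6,6-trimethylcyclohex-1-en-1-yl trifluoromethanesulfonate | CC1=C(OS(=O)(=O)C(F)(F)F)C(C)(C)C[C@H](O[Si](C)(C)C(C)(C)C)C1 | intermediate
6 | ethynyltrimethylsilane | C#C[Si](C)(C)C | starting material
7 | tert-butyldimethyl({(1R)-3,5,5-trimethyl-4-[(trimethylsilyl)ethynyl]cyclohex-3-en-1-yl}oxy)silane | CC1=C(C#C[Si](C)(C)C)C(C)(C)C[C@H](O[Si](C)(C)C(C)(C)C)C1 | intermediate
8 | (1R)-4-ethynyl-3,5,5-trimethylcyclohex-3-en-1-ol | C#CC1=C(C)C[C@@H](O)CC1(C)C | intermediate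
9 | diethyl (3-oxobutan-2-yl)phosphonate | CCOP(=O)(OCC)C(C)C(C)=O | starting material
10 | sodium lithium dianion of diethyl (3-oxobutan-2-yl)phosphonate (terminal carbanion, phosphonate-stabilised enolate) | [Na+].[Li+].[CH2-]C([O-])=C(C)P(=O)(OCC)OCC | intermediate
11 | diethyl {4-[(1S,4S)-4-[(tert-butyldimethylsilyl)oxy]-1-hydroxy-2,6,6-trimethylcyclohex-2-en-1-yl]-3-oxobutan-2-yl}phosphonate (epimers at the P-bearing carbon) | CC1=C[C@@H](O[Si](C)(C)C(C)(C)C)CC(C)(C)[C@@]1(O)CC(=O)C(C)P(=O)(OCC)OCC | intermediate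
12 | diethyl {4-[(1S,4S)-1,4-dihydroxy-2,6,6-trimethylcyclohex-2-en-1-yl]-3-oxobutan-2-yl}phosphonate | CC1=C[C@@H](O)CC(C)(C)[C@@]1(O)CC(=O)C(C)P(=O)(OCC)OCC | intermediate
13 | diethyl {4-[(1S)-1-hydroxy-2,6,6-trimethyl-4-oxocyclohex-2-en-1-yl]-3-oxobutan-2-yl}phosphonate | CC1=CC(=O)CC(C)(C)[C@@]1(O)CC(=O)C(C)P(=O)(OCC)OCC | intermediate
14 | 1-bromobut-2-yne | CC#CCBr | starting material
15 | diethyl but-2-yn-1-ylphosphonate | CC#CCP(=O)(OCC)OCC | intermediate
16 | (2E,4E,6E)-2,7-dimethylocta-2,4,6-trienedial | O=C/C(C)=C/C=C/C=C(\C)C=O | starting material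
17 | sodium salt of the α-carbanion of diethyl but-2-yn-1-ylphosphonate | [Na+].CC#C[CH-]P(=O)(OCC)OCC | intermediate
18 | (2E,4E,6E,8E)-2,7-dimethyldodeca-2,4,6,8-tetraen-10-ynal | O=C/C(C)=C/C=C/C=C(C)/C=C/C#CC | intermediate
19 | (triphenylphosphoranylidene)acetaldehyde | O=CC=P(c1ccccc1)(c1ccccc1)c1ccccc1 | starting material
20 | (2E,4E,6E,8E,10E)-4,9-dimethyltetradeca-2,4,6,8,10-pentaen-12-ynal | O=C/C=C/C(C)=C/C=C/C=C(C)/C=C/C#CC | intermediate
21 | (4S)-4-hydroxy-3,5,5-trimethyl-4-[(3E,5E,7E,9E,11E,13E)-3,7,12-trimethyl-2-oxoheptadeca-3,5,7,9,11,13-hexaen-15-yn-1-yl]cyclohex-2-en-1-one | CC1=CC(=O)CC(C)(C)[C@@]1(O)CC(=O)/C(C)=C/C=C/C(C)=C/C=C/C=C(C)/C=C/C#CC | intermediate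
22 | (4S)-4-hydroxy-4-[(3E,5E,7E,9E,11E,13E,15E)-18-[(4R)-4-hydroxy-2,6,6-trimethylcyclohex-1-en-1-yl]-3,7,12,16-tetramethyl-2-oxooctadeca-3,5,7,9,11,13,15-heptaen-17-yn-1-yl]-3,5,5-trimethylcyclohex-2-en-1-one | CC1=CC(=O)CC(C)(C)[C@@]1(O)CC(=O)/C(C)=C/C=C/C(C)=C/C=C/C=C(C)/C=C/C=C(\C)C#CC1=C(C)C[C@@H](O)CC1(C)C | target

**Step count and risks**

Total step count: 13. Longest linear sequence: 7 steps (steps 1, 2, 6, 7, 8, 12, 13).

Steps most likely to fail:

1. Step 13 (proposed new method). The alkynylpalladium species may add to the only vinylogously activated triple bond with the wrong regiochemistry or too slowly, so that self-addition of 8 or palladium-hydride scrambling of the polyene geometry takes over. The fallback uses known chemistry and makes the C8'–C9' bond first on a true acceptor alkyne, then grows the chain. It sets out from 8: Pd(OAc)2/tris(2,6-dimethoxyphenyl)phosphine-catalysed addition of 8 to ethyl but-2-ynoate should give ethyl (2E)-5-[(4R)-4-hydroxy-2,6,6-trimethylcyclohex-1-en-1-yl]-3-methylpent-2-en-4-ynoate F1. Reduction with i-Bu2AlH gives (1R)-4-[(3E)-5-hydroxy-3-methylpent-3-en-1-yn-1-yl]-3,5,5-trimethylcyclohex-3-en-1-ol F2, and PPh3·HBr converts the allylic alcohol into [(2E)-5-[(4R)-4-hydroxy-2,6,6-trimethylcyclohex-1-en-1-yl]-3-methylpent-2-en-4-yn-1-yl]triphenylphosphonium bromide F3. Wittig reaction of F3 with an excess of 16 (NaOMe, CH2Cl2/MeOH, then thermal equilibration to the all-E isomer) gives (2E,4E,6E,8E,10E)-13-[(4R)-4-hydroxy-2,6,6-trimethylcyclohex-1-en-1-yl]-2,7,11-trimethyltrideca-2,4,6,8,10-pentaen-12-ynal F4. Wittig homologation with 19 gives (2E,4E,6E,8E,10E,12E)-15-[(4R)-4-hydroxy-2,6,6-trimethylcyclohex-1-en-1-yl]-4,9,13-trimethylpentadeca-2,4,6,8,10,12-hexaen-14-ynal F5, and Horner–Wadsworth–Emmons reaction of F5 with 13 (Ba(OH)2, wet THF) comes back to the route at 22.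

2. Step 6. The dianion may attack the other face of the ketone if the conformational bias is weaker than assumed, may add in conjugate fashion at C3, or the addition may revert on warming. The fallback replaces substrate induction by a separable auxiliary and sets out from 1: ketalisation of the unhindered carbonyl with (2R,3R)-butane-2,3-diol (TsOH, benzene, water removal) gives (2R,3R)-2,3,7,9,9-pentamethyl-1,4-dioxaspiro[4.5]dec-6-en-8-one F6. Addition of dianion 10 gives two carbinol epimers that are diastereomers and are separated by chromatography, the wanted one being diethyl {4-[(2R,3R,8S)-8-hydroxy-2,3,7,9,9-pentamethyl-1,4-dioxaspiro[4.5]dec-6-en-8-yl]-3-oxobutan-2-yl}phosphonate F7. Mild aqueous acid (oxalic acid, THF/H2O) removes the ketal and comes back to the route at 13.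

3. Step 12. Under the basic olefination conditions the tertiary β-hydroxy ketone may undergo retro-aldol cleavage while the poorly electrophilic polyenal reacts slowly. The fallback inverts the order of bond formation so that the aldol is made last under kinetic conditions; it sets out from 9 and 20 and also uses 3. Horner–Wadsworth–Emmons reaction of 9 with 20 (NaH, THF) gives (3E,5E,7E,9E,11E,13E)-3,7,12-trimethylheptadeca-3,5,7,9,11,13-hexaen-15-yn-2-one F8. Kinetic deprotonation with LiN(i-Pr)2 at −78 °C gives the lithium enolate of that methyl ketone F9, which is added to 3 at −78 °C and quenched cold to give (3E,5E,7E,9E,11E,13E)-1-[(1S,4S)-4-[(tert-butyldimethylsilyl)oxy]-1-hydroxy-2,6,6-trimethylcyclohex-2-en-1-yl]-3,7,12-trimethylheptadeca-3,5,7,9,11,13-hexaen-15-yn-2-one F10, with the facial control of step 6. HF·pyridine gives (3E,5E,7E,9E,11E,13E)-1-[(1S,4S)-1,4-dihydroxy-2,6,6-trimethylcyclohex-2-en-1-yl]-3,7,12-trimethylheptadeca-3,5,7,9,11,13-hexaen-15-yn-2-one F11, and MnO2 oxidation comes back to the route at 21.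

**Further compounds**

F1 | step 13 | ethyl (2E)-5-[(4R)-4-hydroxy-2,6,6-trimethylcyclohex-1-en-1-yl]-3-methylpent-2-en-4-ynoate | CCOC(=O)/C=C(\C)C#CC1=C(C)C[C@@H](O)CC1(C)C
F2 | step 13 | (1R)-4-[(3E)-5-hydroxy-3-methylpent-3-en-1-yn-1-yl]-3,5,5-trimethylcyclohex-3-en-1-ol | OC/C=C(\C)C#CC1=C(C)C[C@@H](O)CC1(C)C
F3 | step 13 | [(2E)-5-[(4R)-4-hydroxy-2,6,6-trimethylcyclohex-1-en-1-yl]-3-methylpent-2-en-4-yn-1-yl]triphenylphosphonium bromide | [Br-].C(/C=C(\C)C#CC1=C(C)C[C@@H](O)CC1(C)C)[P+](c1ccccc1)(c1ccccc1)c1ccccc1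
F4 | step 13 | (2E,4E,6E,8E,10E)-13-[(4R)-4-hydroxy-2,6,6-trimethylcyclohex-1-en-1-yl]-2,7,11-trimethyltrideca-2,4,6,8,10-pentaen-12-ynal | O=C/C(C)=C/C=C/C=C(C)/C=C/C=C(\C)C#CC1=C(C)C[C@@H](O)CC1(C)C
F5 | step 13 | (2E,4E,6E,8E,10E,12E)-15-[(4R)-4-hydroxy-2,6,6-trimethylcyclohex-1-en-1-yl]-4,9,13-trimethylpentadeca-2,4,6,8,10,12-hexaen-14-ynal | O=C/C=C/C(C)=C/C=C/C=C(C)/C=C/C=C(\C)C#CC1=C(C)C[C@@H](O)CC1(C)C
F6 | step 6 | (2R,3R)-2,3,7,9,9-pentamethyl-1,4-dioxaspiro[4.5]dec-6-en-8-one | CC1=CC2(CC(C)(C)C1=O)O[C@H](C)[C@@H](C)O2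
F7 | step 6 | diethyl {4-[(2R,3R,8S)-8-hydroxy-2,3,7,9,9-pentamethyl-1,4-dioxaspiro[4.5]dec-6-en-8-yl]-3-oxobutan-2-yl}phosphonate | CC1=CC2(CC(C)(C)[C@@]1(O)CC(=O)C(C)P(=O)(OCC)OCC)O[C@H](C)[C@@H](C)O2
F8 | step 12 | (3E,5E,7E,9E,11E,13E)-3,7,12-trimethylheptadeca-3,5,7,9,11,13-hexaen-15-yn-2-one | CC(=O)/C(C)=C/C=C/C(C)=C/C=C/C=C(C)/C=C/C#CC
F9 | step 12 | lithium (3E,5E,7E,9E,11E,13E)-3,7,12-trimethylheptadeca-1,3,5,7,9,11,13-heptaen-15-yn-2-olate | [Li+].C=C([O-])/C(C)=C/C=C/C(C)=C/C=C/C=C(C)/C=C/C#CC
F10 | step 12 | (3E,5E,7E,9E,11E,13E)-1-[(1S,4S)-4-[(tert-butyldimethylsilyl)oxy]-1-hydroxy-2,6,6-trimethylcyclohex-2-en-1-yl]-3,7,12-trimethylheptadeca-3,5,7,9,11,13-hexaen-15-yn-2-one | CC1=C[C@@H](O[Si](C)(C)C(C)(C)C)CC(C)(C)[C@@]1(O)CC(=O)/C(C)=C/C=C/C(C)=C/C=C/C=C(C)/C=C/C#CC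
F11 | step 12 | (3E,5E,7E,9E,11E,13E)-1-[(1S,4S)-1,4-dihydroxy-2,6,6-trimethylcyclohex-2-en-1-yl]-3,7,12-trimethylheptadeca-3,5,7,9,11,13-hexaen-15-yn-2-one | CC1=C[C@@H](O)CC(C)(C)[C@@]1(O)CC(=O)/C(C)=C/C=C/C(C)=C/C=C/C=C(C)/C=C/C#CC
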